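| flask | starting material | coupling partner | free catalyst | product | time |
|---|---|---|---|---|---|
| larch | 0.600 M | 0.600 M | 0.00120 M |  |  |
| alder | 0.600 M | 0.900 M | 0.00120 M |  |  |
| cedar | 1.80 M | 0.600 M | 0.00120 M |  |  |
| oak | 0.600 M | 0.600 M | 0.00240 M |  |  |
| maple | 0.600 M | 0.600 M | 0.00120 M | 0.180 M | 18 h |

- larch run (time / h: [product] / M): 1.0: 0.066; 3.1: 0.181; 5.9: 0.262; 9.4: 0.324; 13: 0.350; 18: 0.379
- alder run (time / h: [product] / M): 1.0: 0.092; 3.1: 0.228; 5.9: 0.346; 9.4: 0.425; 13: 0.447; 18: 0.452
- cedar run (time / h: [product] / M): 1.0: 0.063; 3.1: 0.187; 5.9: 0.310; 9.4: 0.405; 13: 0.457; 18: 0.493
- oak run (time / h: [product] / M): 1.0: 0.112; 3.1: 0.278; 5.9: 0.374; 9.4: 0.421; 13: 0.442; 18: 0.441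

(standard deviation of a reading: 0.006 M)

- the power of [coupling partner] that the first rate follows, about the charge of the larch run; measure it at two percent of starting material made into product
- the power of [free catalyst] that the first rate follows, about the charge of the larch run; measure it at two percent of starting material made into product
- product in the maple run at 18 h, as a share of the starting material charged

- Overall: starting material + coupling partner -> product, with free catalyst as catalyst.
- Constant volume, constant temperature.
- The analysis sees a species whether free or bound.
- An order is taken over about fifteen percent of the charge, up and down.
- A share of product counts the product that was charged too.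

**Question turned.** Product charged counts towards the share, so I asked what would have to be true for the maple run to finish below the larch run, which read 0.379 M at 18 h. Maple, holding 0.180 M from the start, would have to make less than 0.199 M of new product in those hours.

**Catalyst-hours.** I treated the rate as a constant A times [coupling partner] while the catalyst is fresh, leaving starting material out of the reckoning, and the first hour of the larch run gives A = 0.116 /h. Then the natural logarithm of charged over remaining coupling partner, divided by A, gives τ. For the larch run at 18 h this is 8.58 h: its catalyst-hours, the hours of fresh catalyst that the flask has effectively had. Maple would finish below larch with a τ under 3.46 h, a cut by a factor of 2.48.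

**My reckoning.** The oak run levelled at 0.441 M with 0.159 M of coupling partner unused, and the alder run levelled at 0.452 M. I read this as catalyst deactivation tied to product, and took τ as inversely proportional to time-averaged product. Larch averaged 0.276 M. Adding the charge to that average gives the maple run a τ of 5.20 h, more than the 3.46 h of the turned question. That τ makes 0.272 M of new product, so I committed to 75.4%.

**The forecast.** The forecast gave 0.8 for the order in coupling partner, 0.9 for the order in free catalyst and, holding that “charged product should shorten catalyst life”, 80% for the maple run, higher than my figure.

**The flask.** The order in coupling partner came out at 0.94, the order in free catalyst at 1.0, and the maple run gave 83.4%.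

    free catalyst + starting material ⇌ catalyst-substrate complex, settled at all times (8.620 /M)
    catalyst-substrate complex + coupling partner ⇌ ternary complex, settled at all times (0.1840 /M)
    ternary complex → product + free catalyst (651.6 /h)
    free catalyst + product → spent catalyst + product (1.627 /M/h)

**Catalyst-hours again.** Spent catalyst forms from free catalyst and product with constant 1.63 /M/h. The new product of the maple run reads back as a τ of 6.57 h, more than my 5.20 h and less than the 8.58 h of the larch run. The alder run averaged 0.353 M of product, so scaling larch's τ predicts 6.71 h for it, and its last reading, on the same A, gives 5.99 h.

Readings and results are simulated from invented constants, noise included.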